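## Retrosynthetic overview
1. Aspidin PB ⇒ cut the aryl C–CH2 bond. This gives ψ-aspidinol, which has a single free ring C–H, and the 4-methylidene enetrione of ring A. No formaldehyde is used, so no homodimers form.
2. Methylidene enetrione ⇒ dehydrogenation of the ring C–CH3 of methylpropionylfilicinic acid. The bridge carbon is carried in as a methyl group.
3. Key step: methylpropionylfilicinic acid ⇒ flopropione by a one-flask triple C-methylation (2 + 1 on the two equivalent ring C–H). This ends both the aromaticity and the mirror symmetry. Flopropione ⇒ phloroglucinol + propionyl chloride.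
4. ψ-Aspidinol ⇒ 2-methylphloroglucinol by C-butyrylation, then O-methylation of the chelated, hindered OH while the other two OH groups are benzyl ethers.
5. No ring is formed. Both six-membered rings come from the phenols, and ring A is dearomatised before the two rings are joined.

Assumption: aspidin PB has no stereocentre and is achiral, so no enantiocontrol is needed. Enol tautomers are drawn as in the target SMILES.

## Route

Step 1
Reactants: 1 phloroglucinol; 2 propionyl chloride
Product: 3 flopropione (1-(2,4,6-trihydroxyphenyl)propan-1-one)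
Conditions: AlCl3 (3.5 equiv), CH2Cl2/PhNO2 1:1, 0 → 45 °C, 4 h; ice/1 M HCl
Reagents that add atoms: propionyl chloride (2), CCC(=O)Cl
Why: Friedel–Crafts acylation: the three C–H positions of 1 are equivalent and the chelated ketone–AlCl3 complex formed after the first acylation is deactivated, so the reaction stops at the mono-ketone, and no stereocentre is formed.

Step 2
Reactants: 3 flopropione; 4 iodomethane
Product: 7 methylpropionylfilicinic acid (3,5-dihydroxy-4,6,6-trimethyl-2-propanoylcyclohexa-2,4-dien-1-one), via 3-methylflopropione 5 (not isolated), via propionylfilicinic acid 6 (not isolated)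
Conditions: MeI (3.2 equiv), NaOMe (4.2 equiv), MeOH, 0 → 40 °C, 16 h; 1 M HCl; chromatography
Reagents that add atoms: iodomethane (4), CI
Why: Alkylative dearomatisation by exhaustive C-methylation of an acylphloroglucinol polyanion (a known reaction type): in MeOH the hydrogen-bonded oxyanions alkylate at carbon, the second methyl enters at the already methylated, most electron-rich carbon and locks the ring as the non-aromatic β-triketone 6, the third takes the last ring C–H, the delocalised anion of 7 plus limiting MeI holds back a fourth methylation, and the quaternary carbon bears two identical groups so no stereocentre arises.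

Step 3
Reactants: 8 2-methylphloroglucinol (2,4,6-trihydroxytoluene); 9 butyryl chloride
Product: 10 1-(2,4,6-trihydroxy-3-methylphenyl)butan-1-one
Conditions: AlCl3 (3.5 equiv), CH2Cl2/PhNO2 1:1, 0 → 45 °C, 4 h; ice/1 M HCl
Reagents that add atoms: butyryl chloride (9), CCCC(=O)Cl
Why: Friedel–Crafts acylation: the two free ring positions of 8 are related by its mirror plane, so only one mono-ketone can form, and the acyl group deactivates the ring against a second acylation.

Step 4
Reactants: 10 1-(2,4,6-trihydroxy-3-methylphenyl)butan-1-one; 11 benzyl bromide; 4 iodomethane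
Product: 13 1-[4,6-bis(benzyloxy)-2-methoxy-3-methylphenyl]butan-1-one, via dibenzyl ether 12 (not isolated)
Conditions: BnBr (2.05 equiv), K2CO3 (5 equiv), DMF, rt → 50 °C, 6 h; then MeI (5 equiv), same flask, 50 °C (sealed), 16 h
Reagents that add atoms: benzyl bromide (11), BrCc1ccccc1; iodomethane (4), CI
Why: Williamson etherification under kinetic control: the unchelated para OH and the less hindered ortho OH take the two benzyl groups, while the OH between C=O and CH3 stays locked in the hydrogen-bond chelate and buttressed by the methyl group until the small electrophile MeI is supplied in excess.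

Step 5
Reactants: 13 1-[4,6-bis(benzyloxy)-2-methoxy-3-methylphenyl]butan-1-one
Product: 14 ψ-aspidinol (1-(4,6-dihydroxy-2-methoxy-3-methylphenyl)butan-1-one)
Conditions: H2 (1 atm), 10% Pd/C, EtOAc/MeOH, rt
Reagents that add atoms: none
Why: Catalytic hydrogenolysis of benzyl aryl ethers: the methyl ether and the electron-rich, doubly ortho-substituted aryl ketone are inert at 1 atm and room temperature.

Step 6
Reactants: 7 methylpropionylfilicinic acid; 14 ψ-aspidinol
Product: 16 aspidin PB (4-[(3-butanoyl-2,6-dihydroxy-4-methoxy-5-methylphenyl)methyl]-3,5-dihydroxy-6,6-dimethyl-2-propanoylcyclohexa-2,4-dien-1-one), via methylidene enetrione 15 (not isolated)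
Conditions: Ag2O (1.0 equiv), TEMPO (0.3 equiv), 14 (1.2 equiv), THF, Ar, dark, 0 °C → rt, 7 added over 2 h by syringe pump; Celite, 1 M HCl wash
Reagents that add atoms: none
Why: Proposed new method: the much more acidic triketone 7 (pKa about 5, against about 8 for 14) is ionised and oxidised first by Ag(I), its C4 radical is trapped by TEMPO and loses TEMPO-H (re-oxidised by Ag2O) to give enetrione 15, which is kept dilute and is captured by the only free, doubly OH-flanked carbon of 14 in a Michael/Friedel–Crafts addition followed by enolisation and rearomatisation; the closest known reaction types are the TEMPO/Ag2O dehydrogenation of ring-methyl acylfilicinic acids with in situ hetero-Diels–Alder trapping and the addition of acylphloroglucinols to Knoevenagel-derived alkylidene β-triketones, and no stereocentre is formed.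

## Compound list
1 | phloroglucinol | Oc1cc(O)cc(O)c1 | starting material
2 | propionyl chloride | CCC(=O)Cl | starting material
3 | flopropione, 1-(2,4,6-trihydroxyphenyl)propan-1-one | CCC(=O)c1c(O)cc(O)cc1O | intermediate
4 | iodomethane | CI | starting material
5 | 3-methylflopropione, 1-(2,4,6-trihydroxy-3-methylphenyl)propan-1-one | CCC(=O)c1c(O)cc(O)c(C)c1O | intermediate
6 | propionylfilicinic acid, 3,5-dihydroxy-6,6-dimethyl-2-propanoylcyclohexa-2,4-dien-1-one | CCC(=O)C1=C(O)C=C(O)C(C)(C)C1=O | intermediate
7 | methylpropionylfilicinic acid, 3,5-dihydroxy-4,6,6-trimethyl-2-propanoylcyclohexa-2,4-dien-1-one | CCC(=O)C1=C(O)C(C)=C(O)C(C)(C)C1=O | intermediate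
8 | 2-methylphloroglucinol | Cc1c(O)cc(O)cc1O | starting material
9 | butyryl chloride | CCCC(=O)Cl | starting material
10 | 1-(2,4,6-trihydroxy-3-methylphenyl)butan-1-one | CCCC(=O)c1c(O)cc(O)c(C)c1O | intermediate
11 | benzyl bromide | BrCc1ccccc1 | starting material
12 | 1-[4,6-bis(benzyloxy)-2-hydroxy-3-methylphenyl]butan-1-one | CCCC(=O)c1c(O)c(C)c(OCc2ccccc2)cc1OCc1ccccc1 | intermediate
13 | 1-[4,6-bis(benzyloxy)-2-methoxy-3-methylphenyl]butan-1-one | CCCC(=O)c1c(OC)c(C)c(OCc2ccccc2)cc1OCc1ccccc1 | intermediate
14 | ψ-aspidinol, 1-(4,6-dihydroxy-2-methoxy-3-methylphenyl)butan-1-one | CCCC(=O)c1c(O)cc(O)c(C)c1OC | intermediate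
15 | 3-hydroxy-6,6-dimethyl-4-methylidene-2-propanoylcyclohex-2-ene-1,5-dione | CCC(=O)C1=C(O)C(=C)C(=O)C(C)(C)C1=O | intermediate
16 | aspidin PB (achiral) | CCCC(=O)c1c(O)c(CC2=C(O)C(C)(C)C(=O)C(C(=O)CC)=C2O)c(O)c(C)c1OC | target

## Step count and risks
Total step count: 6. The branches are 1 → 3 → 7 and 8 → 10 → 13 → 14, followed by one coupling.
Longest linear sequence: 4 steps (8 → 10 → 13 → 14 → 16).

**Step 6 (most likely to fail).**
- Ag2O/TEMPO may also oxidise 14.
- The product 16 carries the same alkyl-enol motif as 7, so it may be oxidised further.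
- Enetrione 15 may dimerise before it is trapped.

The fallback reverses the polarity and needs no oxidant. It sets out from 14, with its partner 6 obtained from 3, and comes back at 16.
- 14 is aminomethylated at its only free ring position (aq. CH2O, Me2NH, EtOH, rt). This gives the Mannich base 1-{3-[(dimethylamino)methyl]-2,4-dihydroxy-6-methoxy-5-methylphenyl}butan-1-one F1.
- 3 is methylated with only 2.1 equiv MeI, and 6 is isolated.
- F1 and 6 are heated in dioxane at 100 °C. Amine loss gives the ring-B ortho-quinone methide 4-butanoyl-5-hydroxy-3-methoxy-2-methyl-6-methylidenecyclohexa-2,4-dien-1-one F2.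
- Enol 6 captures F2 at its single free ring carbon and gives 16.

**Step 2.** Stopping at three methyl groups may give inseparable mixtures of 6, 7 and the tetramethyl compound. The fallback installs two methyl groups without alkyl halide and leaves one dearomatising alkylation. It sets out from 3 and comes back at 7.
- Double Mannich reaction (aq. CH2O, Me2NH, EtOH) gives 1-{3,5-bis[(dimethylamino)methyl]-2,4,6-trihydroxyphenyl}propan-1-one F3.
- Hydrogenolysis (H2, Pd/C, MeOH/AcOH, 50 °C) gives the symmetric 1-(2,4,6-trihydroxy-3,5-dimethylphenyl)propan-1-one F4.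
- One C-methylation (1.05 equiv MeI, NaOMe, MeOH) at either of the two equivalent C–CH3 carbons gives 7.

**Step 4.**
- Benzyl bromide may C-benzylate the free ring carbon.
- Discrimination between the two ortho OH groups may be imperfect.
- Methylation of the hindered chelated OH may be slow.

The fallback differentiates the OH groups by sulfonylation instead of alkylation and unmasks by hydrolysis instead of hydrogenolysis. It sets out from 10 and comes back at 14.
- TsCl (2.05 equiv), K2CO3, acetone, reflux gives 1-[2-hydroxy-3-methyl-4,6-bis(tosyloxy)phenyl]butan-1-one F5. The sulfur electrophile cannot alkylate ring carbon and is bulkier, so it distinguishes the two ortho OH groups better.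
- Me2SO4, K2CO3, acetone, reflux gives 1-[2-methoxy-3-methyl-4,6-bis(tosyloxy)phenyl]butan-1-one F6.
- KOH in aqueous dioxane at 80 °C, then acid, gives 14.

## Further compounds
F1 | step 6 | 1-{3-[(dimethylamino)methyl]-2,4-dihydroxy-6-methoxy-5-methylphenyl}butan-1-one | CCCC(=O)c1c(O)c(CN(C)C)c(O)c(C)c1OC
F2 | step 6 | 4-butanoyl-5-hydroxy-3-methoxy-2-methyl-6-methylidenecyclohexa-2,4-dien-1-one | CCCC(=O)C1=C(O)C(=C)C(=O)C(C)=C1OC
F3 | step 2 | 1-{3,5-bis[(dimethylamino)methyl]-2,4,6-trihydroxyphenyl}propan-1-one | CCC(=O)c1c(O)c(CN(C)C)c(O)c(CN(C)C)c1O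
F4 | step 2 | 1-(2,4,6-trihydroxy-3,5-dimethylphenyl)propan-1-one | CCC(=O)c1c(O)c(C)c(O)c(C)c1O
F5 | step 4 | 1-[2-hydroxy-3-methyl-4,6-bis(tosyloxy)phenyl]butan-1-one | CCCC(=O)c1c(O)c(C)c(OS(=O)(=O)c2ccc(C)cc2)cc1OS(=O)(=O)c1ccc(C)cc1
F6 | step 4 | 1-[2-methoxy-3-methyl-4,6-bis(tosyloxy)phenyl]butan-1-one | CCCC(=O)c1c(OC)c(C)c(OS(=O)(=O)c2ccc(C)cc2)cc1OS(=O)(=O)c1ccc(C)cc1
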